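**Plan**

- Retrosynthesis: the pyrrole is first taken back to a 3-hydroxy-1-tosylpyrrolidine (water re-added across C3–C4, toluenesulfinic acid across N1–C2). That ring is then cut at N1–C5 and at C2–C3.
- Enabling feature: N1 together with C2 and its methyl ester is a glycine ester. C3 (bearing the nonadecyl chain), C4 and C5 are the carbonyl, α and β carbons of an alkyl vinyl ketone, and C4 and C5 carry only hydrogen, as a vinyl group requires.
- The vinyl ketone is cut at its carbonyl–vinyl bond (icosanoic acid as its Weinreb amide plus a vinyl Grignard reagent), and the sulfonamide at N–S.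
- Forward: the C22 enone is assembled (steps 1–2) and the glycinate is tosylated (step 3). The only ring, N1–C2–C3–C4–C5, closes in step 4 (N1–C5 first, then C2–C3), and steps 5–6 aromatise it by loss of water and p-toluenesulfinate.
- Stereochemistry: the target has no stereocentre. The two centres created in step 4 form without control and disappear on aromatisation.

Key step: step 4

Remark: the dehydration product of step 5 is drawn as the 2,5-dihydropyrrole; any alkene isomers formed beside it would be carried forward together, since all should converge on the same pyrrole in step 6.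

**Route**

Step 1
Reactants: 1 icosanoic acid; 2 N,O-dimethylhydroxylamine hydrochloride
Product: 4 N-methoxy-N-methylicosanamide, via 1-icosanoylimidazole 3 (not isolated)
Conditions: CDI (1.1 equiv), THF, 40 °C until gas evolution stops; then 2 (1.2 equiv), rt
Reagents that add atoms: 1,1'-carbonyldiimidazole, O=C(n1ccnc1)n1ccnc1 (supplies the imidazolyl group of 3 only; none of its atoms remain in 4)
Why: Carbonyldiimidazole turns the acid into acylimidazole 3 with loss of CO2, and N,O-dimethylhydroxylamine then displaces imidazole in a standard Weinreb amide formation; no stereocentre is involved.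

Step 2
Reactants: 4 N-methoxy-N-methylicosanamide; 5 vinylmagnesium bromide (CH2=CHMgBr)
Product: 7 docos-1-en-3-one, via bromomagnesium hemiaminal chelate 6 (not isolated)
Conditions: CH2=CHMgBr (1.5 equiv, THF solution), THF, 0 °C; inverse quench into cold 2 M aq. HCl/Et2O; trace BHT, used promptly
Reagents that add atoms: none
Why: Weinreb ketone synthesis, in which the Grignard reagent adds once to give the five-membered magnesium chelate 6 that cannot collapse before the quench, and the inverse quench into cold acid protonates the released N,O-dimethylhydroxylamine at once so that it should not add to the new enone.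

Step 3
Reactants: 8 glycine methyl ester hydrochloride; 9 p-toluenesulfonyl chloride
Product: 10 methyl N-tosylglycinate
Conditions: Et3N (2.2 equiv), CH2Cl2, 0 °C to rt
Reagents that add atoms: none
Why: N-sulfonylation of a primary amine by a sulfonyl chloride under Et3N; the sulfonamide formed is far less nucleophilic than the amine, so a second tosylation is not expected.

Step 4
Reactants: 10 methyl N-tosylglycinate; 7 docos-1-en-3-one
Product: 12 methyl 3-hydroxy-3-nonadecyl-1-tosylpyrrolidine-2-carboxylate (racemic, mixture of diastereomers), via open-chain aza-Michael adduct 11 (not isolated)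
Conditions: 10 (1.2 equiv), DBU (2 equiv), THF, 0 °C; slow addition of 7 in THF; then rt
Reagents that add atoms: none
Why: DBU deprotonates the sulfonamide N–H of 10, and the soft nitrogen anion adds in conjugate fashion to the unsubstituted CH2 terminus of 7 (N1–C5) to give keto ester 11, whose glycinate carbon, now flanked by the ester and the sulfonylated nitrogen, is enolised reversibly and attacks the ketone (C2–C3). The closest known reaction type is the Kenner pyrrole synthesis, an aza-Michael/intramolecular aldol cascade between N-sulfonylglycine esters and vinyl ketones. The single ring closes by a 5-exo-trig (enolexo) aldol addition, the ketone carbon being the only electrophile the glycinate carbon can reach through a five-membered transition state. C2 and C3 become stereocentres without any controlling element, so 12 should form as a racemic mixture of diastereomers, which is harmless because both carbons become sp2 centres in steps 5 and 6. The step needs nitrogen to react 1,4 before carbon reacts at all, and this is secured by the sulfonamide N–H being far more acidic than the glycinate C–H, so that carbon nucleophilicity is unmasked only after N-alkylation. Slow addition of 7 to a slight excess of 10 at 0 °C keeps the stationary enone concentration low and should suppress base-induced oligomerisation and double Michael addition.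

Step 5
Reactants: 12 methyl 3-hydroxy-3-nonadecyl-1-tosylpyrrolidine-2-carboxylate
Product: 14 methyl 3-nonadecyl-1-tosyl-2,5-dihydro-1H-pyrrole-2-carboxylate (racemic), via tertiary dichlorophosphate ester 13 (not isolated)
Conditions: POCl3 (3 equiv), pyridine, 0 °C to rt
Reagents that add atoms: phosphoryl chloride, O=P(Cl)(Cl)Cl (supplies the dichlorophosphoryl group of 13 only; none of its atoms remain in 14)
Why: Dehydration of a tertiary alcohol by POCl3 in pyridine, in which O-phosphorylation gives dichlorophosphate 13 and pyridine-induced E2 loss of dichlorophosphate gives the ring alkene; the C3 stereocentre is removed, and the alkene regiochemistry is not critical because every isomer leads to the same pyrrole.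

Step 6
Reactants: 14 methyl 3-nonadecyl-1-tosyl-2,5-dihydro-1H-pyrrole-2-carboxylate
Product: 16 methyl 3-nonadecyl-1H-pyrrole-2-carboxylate, via 2H-pyrrole tautomer 15 (not isolated)
Conditions: NaOMe (3 equiv), dry MeOH/THF (1:1), rt to 50 °C; aq. NH4Cl work-up
Reagents that add atoms: none
Why: E1cB elimination, in which methoxide removes the C2 proton (activated by the ester and the allylic position), p-toluenesulfinate leaves from nitrogen to give 2H-pyrrole 15, and a prototropic shift to the aromatic 1H-pyrrole drives the sequence; methoxide in methanol matches the methyl ester, so ester exchange is degenerate.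

**Compound list**

1 | icosanoic acid | CCCCCCCCCCCCCCCCCCCC(=O)O | starting material
2 | N,O-dimethylhydroxylamine hydrochloride | CNOC.Cl | starting material
3 | 1-(1H-imidazol-1-yl)icosan-1-one (1-icosanoylimidazole) | CCCCCCCCCCCCCCCCCCCC(=O)n1ccnc1 | intermediate
4 | N-methoxy-N-methylicosanamide | CCCCCCCCCCCCCCCCCCCC(=O)N(C)OC | intermediate
5 | vinylmagnesium bromide | C=C[Mg]Br | starting material
6 | bromomagnesium 3-[methoxy(methyl)amino]docos-1-en-3-olate (chelated tetrahedral adduct) | CCCCCCCCCCCCCCCCCCCC(O[Mg]Br)(C=C)N(C)OC | intermediate
7 | docos-1-en-3-one | CCCCCCCCCCCCCCCCCCCC(=O)C=C | intermediate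
8 | glycine methyl ester hydrochloride | COC(=O)CN.Cl | starting material
9 | p-toluenesulfonyl chloride | Cc1ccc(S(Cl)(=O)=O)cc1 | starting material
10 | methyl N-tosylglycinate | COC(=O)CNS(=O)(=O)c1ccc(C)cc1 | intermediate
11 | methyl N-(3-oxodocosyl)-N-tosylglycinate | CCCCCCCCCCCCCCCCCCCC(=O)CCN(CC(=O)OC)S(=O)(=O)c1ccc(C)cc1 | intermediate
12 | methyl 3-hydroxy-3-nonadecyl-1-tosylpyrrolidine-2-carboxylate (racemic, mixture of diastereomers) | CCCCCCCCCCCCCCCCCCCC1(O)CCN(S(=O)(=O)c2ccc(C)cc2)C1C(=O)OC | intermediate
13 | methyl 3-[(dichlorophosphoryl)oxy]-3-nonadecyl-1-tosylpyrrolidine-2-carboxylate (mixture of diastereomers) | CCCCCCCCCCCCCCCCCCCC1(OP(=O)(Cl)Cl)CCN(S(=O)(=O)c2ccc(C)cc2)C1C(=O)OC | intermediate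
14 | methyl 3-nonadecyl-1-tosyl-2,5-dihydro-1H-pyrrole-2-carboxylate (racemic) | CCCCCCCCCCCCCCCCCCCC1=CCN(S(=O)(=O)c2ccc(C)cc2)C1C(=O)OC | intermediate
15 | methyl 4-nonadecyl-2H-pyrrole-5-carboxylate | CCCCCCCCCCCCCCCCCCCC1=CCN=C1C(=O)OC | intermediate
16 | methyl 3-nonadecyl-1H-pyrrole-2-carboxylate | CCCCCCCCCCCCCCCCCCCc1cc[nH]c1C(=O)OC | target

**Step count and risks**

Total step count: 6. Longest linear sequence: 5 steps (steps 1, 2, 4, 5, 6 from icosanoic acid); step 3 is a one-step side branch.

Steps most likely to fail:

1. Step 4. Base-induced oligomerisation of the vinyl ketone could outrun the conjugate addition of the sulfonamide, or the aldol equilibrium could remain on the open-chain side and leak into a second Michael addition. The fallback forms the same two ring bonds one oxidation level higher; it sets out from 4 (with 8) and returns at 16. Weinreb amide 4 would be treated with ethynylmagnesium bromide (HC≡CMgBr, THF, 0 °C, inverse acidic quench) to give docos-1-yn-3-one F1. Glycine methyl ester, released from 8 with Et3N in MeOH, should add to the ynone (N1–C5) to give the hydrogen-bonded enaminone methyl N-[(1Z)-3-oxodocos-1-en-1-yl]glycinate F2. NaOMe in hot MeOH should then close C2–C3 by intramolecular aldol condensation, and loss of water gives 16 directly, so steps 5 and 6 are no longer needed.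

2. Step 2. The N,O-dimethylhydroxylamine released at the quench could add in conjugate fashion to the fresh enone, and the enone could polymerise during isolation. The fallback sets out from 4 and returns at 7. Amide 4 would be reduced with LiAlH4 (THF, 0 °C) to icosanal F3, vinylmagnesium bromide 5 would be added to give racemic docos-1-en-3-ol F4, and this stable allylic alcohol would be oxidised with MnO2 in CH2Cl2 (or Dess–Martin periodinane) just before use. No amine is present when the enone is generated.

3. Step 5. Phosphorylation of the hindered tertiary hydroxyl could be sluggish, and chloride substitution or retro-aldol ring opening could compete with elimination. The fallback sets out from 12 and returns at 16. The alcohol would be acylated with trifluoroacetic anhydride and pyridine in CH2Cl2 at 0 °C to give methyl 3-nonadecyl-1-tosyl-3-(trifluoroacetoxy)pyrrolidine-2-carboxylate F5. DBU in toluene at 80 °C should then expel trifluoroacetate by E1cB elimination through the ester enolate to give methyl 3-nonadecyl-1-tosyl-4,5-dihydro-1H-pyrrole-2-carboxylate F6. Under the same base, the dienolate of this alkene should lose p-toluenesulfinate and tautomerise through 15 to 16.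

**Further compounds**

F1 | step 4 | docos-1-yn-3-one | CCCCCCCCCCCCCCCCCCCC(=O)C#C
F2 | step 4 | methyl N-[(1Z)-3-oxodocos-1-en-1-yl]glycinate | CCCCCCCCCCCCCCCCCCCC(=O)/C=C\NCC(=O)OC
F3 | step 2 | icosanal | CCCCCCCCCCCCCCCCCCCC=O
F4 | step 2 | docos-1-en-3-ol (racemic) | CCCCCCCCCCCCCCCCCCCC(O)C=C
F5 | step 5 | methyl 3-nonadecyl-1-tosyl-3-(trifluoroacetoxy)pyrrolidine-2-carboxylate (mixture of diastereomers) | CCCCCCCCCCCCCCCCCCCC1(OC(=O)C(F)(F)F)CCN(S(=O)(=O)c2ccc(C)cc2)C1C(=O)OC
F6 | step 5 | methyl 3-nonadecyl-1-tosyl-4,5-dihydro-1H-pyrrole-2-carboxylate | CCCCCCCCCCCCCCCCCCCC1=C(C(=O)OC)N(S(=O)(=O)c2ccc(C)cc2)CC1
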